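In amounts, this flask starts with less reagent than starting material, so I keep my accounts in amounts.

starting material 0.35 M; reagent in the second phase 0.332 M; time 1.0 h; volume of the second phase over the first 1.0

    reagent in the reaction phase ⇌ reagent in the second phase, rate k1*([reagent in the reaction phase] - [reagent in the second phase]/K1) per volume of the first phase (K1 = 3.4, k1 = 0.37 s⁻¹)
    starting material + reagent in the reaction phase → target (k2 = 0.24 M⁻¹ s⁻¹)
    reagent in the reaction phase + target → over-reacted product (k3 = 0.11 M⁻¹ s⁻¹)
    starting material + target → side product (k4 = 0.019 M⁻¹ s⁻¹)

- percent here means starting material units held: one side product counts as two
- in the second phase: reagent in the second phase; everything else is in the first
- charges count per volume of the first phase; a concentration in a rate is the amount of a species over the volume of its own phase; every rate counts per litre of the first phase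
- run time (flask): 1.0 h

- how much target there is at 1.0 h, in percent of the starting material charged
- part of the starting material charged that has reacted at 1.0 h

I build this flask up one step at a time and watch one sum: target, plus 2 times the reagent left in both phases, minus the starting material left. With the main step alone, each event gains one target and loses one starting material and one reagent, so the sum stands still, and target ends at 94.9 %, reagent being the limiting reagent. The sum starts at 2 times the reagent charged minus the starting material charged, in percent of that starting material: the reagent margin, 89.7 %. Adding the side step leaves the sum alone, since each event takes one target and one starting material, so with both used up target would stand at the margin. Adding over-reaction takes one reagent and one target, so the sum drops by 3, and I must count 3 times the over-reacted product back in. Transfer between the phases moves reagent but doesn't change the sum.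

If starting material and reagent both end near nothing in this flask, target is the margin less 3 times the over-reacted product, and that difference reaches nothing at 29.9 % over-reacted. My reckoning stops there, because it doesn't give the split between the two losses. The forecast does commit: 13.5 % target and 99.6 % reacted, with target “then eroded by over-reaction and by the side reaction”.

The simulation gives 18.7 % target and 99.9 % reacted in this flask. Target lies below the margin through over-reaction and the side step together: striking out the first gives 53.2 %, striking out the second 51.5 %. The margin less 3 times 23.7 % over-reacted product gives 18.6 %, so the forecast's gap of 5.2 percentage points amounts to 1.7 points of over-reacted product.

The neighbour flask charged with 0.59 M of starting material has a margin of 12.5 %. Adding its 8.11 % starting material left and taking off 3 times its 6.78 % over-reacted product gives 0.299 %; computed, that neighbour holds 0.299 % target.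

(All constants belong to no real substance; the run is a simulation.)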